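The numbering used is ring O1, C2(=O), C3 (aroyl), C4 (aryl), C5 and exocyclic C6H–aryl. The plan cuts C4–C5 of the butenolide ring together with the C3–aroyl bond. This unfolds the core into an acyclic 1,6-enyne, the (Z)-4-methoxystyryl ester of a 3-arylpropiolic acid. It exploits that C3=C4 is a latent aryl alkynoate and that C5=C6 is a styryl enol ester whose para-oxygenated ring stabilises a radical or cation at C6. In one operation an aroyl radical adds at C3, the C4 vinyl radical closes the ring 5-exo onto C5, and oxidation with loss of H5 restores the Z-benzylidene. The bromines are carried from commercial arenes; BBr3 ends the route.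

Key step: step 4

Remark: the target has no stereocentre, so "single enantiomer" reduces to a single geometric isomer. That isomer is Z at C5=C6 (aryl on C6 cis to O1), and this is the only stereochemical element to be set.

Step 1
Reactants: 1 3,5-dibromo-4-methoxybenzaldehyde
Product: 2 1,3-dibromo-5-ethynyl-2-methoxybenzene
Conditions: Bestmann–Ohira reagent (1.2 equiv), K2CO3 (2 equiv), MeOH, rt
Reagents that add atoms: Bestmann–Ohira reagent (dimethyl (1-diazo-2-oxopropyl)phosphonate), COP(=O)(OC)C(=[N+]=[N-])C(C)=O
Why: The Seyferth–Gilbert homologation in its Bestmann–Ohira variant turns aryl aldehydes into terminal alkynes under K2CO3/MeOH, which leaves the aryl bromides and the methyl ether untouched where an organolithium-based homologation would not.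

Step 2
Reactants: 2 1,3-dibromo-5-ethynyl-2-methoxybenzene
Product: 4 3-(3,5-dibromo-4-methoxyphenyl)prop-2-ynoic acid, via caesium arylpropiolate 3 (not isolated)
Conditions: CO2 (2 bar), AgI (2 mol %), Cs2CO3 (1.5 equiv), DMF, 50 °C; then 1 M HCl, 0 °C
Reagents that add atoms: carbon dioxide, O=C=O
Why: In this silver(I)-catalysed C–H carboxylation of a terminal alkyne, the silver acetylide formed with Cs2CO3 inserts CO2, and the lithium-free conditions spare the C–Br bonds.

Step 3
Reactants: 4 3-(3,5-dibromo-4-methoxyphenyl)prop-2-ynoic acid; 5 4-ethynylanisole (1-ethynyl-4-methoxybenzene)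
Product: 6 (Z)-2-(4-methoxyphenyl)ethenyl 3-(3,5-dibromo-4-methoxyphenyl)prop-2-ynoate
Conditions: [RuCl2(p-cymene)]2 (1 mol %), P(4-ClC6H4)3 (3 mol %), DMAP (4 mol %), toluene, 60 °C
Reagents that add atoms: none
Why: This ruthenium-catalysed anti-Markovnikov hydro-oxycarbonylation runs through a Ru-vinylidene that takes up the carboxylate at the terminal carbon to give the Z-enol ester, and only the terminal alkyne of 5 can form a vinylidene, so the internal alkyne of 4 should stay intact.

Step 4
Reactants: 6 (Z)-2-(4-methoxyphenyl)ethenyl 3-(3,5-dibromo-4-methoxyphenyl)prop-2-ynoate; 7 3,5-dibromo-4-methoxybenzoic acid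
Product: 13 (Z)-3-(3,5-dibromo-4-methoxybenzoyl)-4-(3,5-dibromo-4-methoxyphenyl)-5-(4-methoxybenzylidene)furan-2(5H)-one (tri-O-methylcadiolide A), via mixed anhydride 8 (not isolated), via aroyl radical 9 (not isolated), via C4 vinyl radical 10 (not isolated), via C6 benzylic radical 11 (not isolated), via C6 benzylic cation 12 (not isolated)
Conditions: 7 (2 equiv), dimethyl dicarbonate (3 equiv), fac-Ir(ppy)3 (2 mol %), 2,6-lutidine (1 equiv), MeCN, blue LEDs (450 nm), rt, Ar
Reagents that add atoms: none
Why: Proposed new method: 7 and dimethyl dicarbonate form mixed anhydride 8, which excited fac-Ir(ppy)3 reduces to methyl carbonate (then CO2 and methoxide) and the nucleophilic aroyl radical 9; 9 adds to the electron-poor alkyne carbon C3 of 6 to give the linear, aryl-stabilised C4 vinyl radical 10, 10 attacks the oxygen-bearing carbon C5 of the styryl ester and thereby forms C4–C5 and the butenolide ring, and the resulting p-anisyl-stabilised C6 radical 11 is oxidised by Ir(IV) to cation 12, which loses the acidic H5 to base and restores C5=C6. The closest known reaction type is the acyl-radical addition/5-exo ipso-cyclisation of aryl 3-arylpropiolates, which builds the same 3-acyl-4-arylbutenolide ring as a 1-oxaspiro[4.5]trienone (or, after ester migration, a 3-acyl-4-arylcoumarin), combined with the known photoredox generation of aroyl radicals from benzoic acids via mixed anhydrides; new are the enol-ester C=C as radical acceptor in place of the arene and the Heck-like radical-polar crossover that ends the cascade. The one ring is closed in the 5-exo-trig mode (C4 radical onto C5, spin expelled to exocyclic C6), favoured over 6-endo attack at C6 kinetically and because only the exo mode yields a benzylic radical. No lasting stereocentre is formed, since C5 of 11 and 12 becomes planar again; the Z geometry of C5=C6 should follow from deprotonation of the rotamer of 12 that keeps the anisyl ring away from the C4 aryl group (A1,3 strain in the E isomer), so the alkene geometry of 6 is of no consequence. The step needs chemoselective attack of 9 on the alkyne and not on C5=C6, secured by polarity matching (nucleophilic radical, acceptor alkyne) and by the hindered, donor-substituted, twisted Z-1,2-disubstituted alkene, and regioselective attack at C3, secured by aryl stabilisation of the radical at C4. The process is redox-neutral, so no external oxidant can attack the electron-rich styryl ester, and the aryl C–Br bonds lie beyond the reducing power of the excited catalyst.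

Step 5
Reactants: 13 tri-O-methylcadiolide A
Product: 15 cadiolide A, (Z)-3-(3,5-dibromo-4-hydroxybenzoyl)-4-(3,5-dibromo-4-hydroxyphenyl)-5-(4-hydroxybenzylidene)furan-2(5H)-one, via tris(dibromoboryl) ether 14 (not isolated)
Conditions: BBr3 (9 equiv), CH2Cl2, −78 °C to rt; then H2O, 0 °C
Reagents that add atoms: none
Why: Lewis-acid cleavage of aryl methyl ethers with BBr3 (aryloxyborane 14 hydrolysed on work-up) is the standard unmasking for aryl-substituted γ-ylidenebutenolides; lactone, diaryl ketone and C–Br bonds are inert to it, and the acidic medium should let any E isomer relax to the favoured Z form.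

Compound list
1 | 3,5-dibromo-4-methoxybenzaldehyde | COc1c(Br)cc(C=O)cc1Br | starting material
2 | 1,3-dibromo-5-ethynyl-2-methoxybenzene | COc1c(Br)cc(C#C)cc1Br | intermediate
3 | caesium 3-(3,5-dibromo-4-methoxyphenyl)prop-2-ynoate (not isolated) | COc1c(Br)cc(C#CC(=O)[O-])cc1Br.[Cs+] | intermediate
4 | 3-(3,5-dibromo-4-methoxyphenyl)prop-2-ynoic acid | COc1c(Br)cc(C#CC(=O)O)cc1Br | intermediate
5 | 4-ethynylanisole | COc1ccc(C#C)cc1 | starting material
6 | (Z)-2-(4-methoxyphenyl)ethenyl 3-(3,5-dibromo-4-methoxyphenyl)prop-2-ynoate | COc1ccc(/C=C\OC(=O)C#Cc2cc(Br)c(OC)c(Br)c2)cc1 | intermediate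
7 | 3,5-dibromo-4-methoxybenzoic acid | COc1c(Br)cc(C(=O)O)cc1Br | starting material
8 | 3,5-dibromo-4-methoxybenzoic methyl carbonic anhydride (not isolated) | COC(=O)OC(=O)c1cc(Br)c(OC)c(Br)c1 | intermediate
9 | 3,5-dibromo-4-methoxybenzoyl radical (not isolated) | COc1c(Br)cc([C]=O)cc1Br | intermediate
10 | C4 vinyl radical, open-chain adduct of 9 to C3 of 6 (not isolated) | COc1ccc(/C=C\OC(=O)C(C(=O)c2cc(Br)c(OC)c(Br)c2)=[C]c2cc(Br)c(OC)c(Br)c2)cc1 | intermediate
11 | C6 benzylic radical, ring-closed butenolide, racemic at transient C5 (not isolated) | COc1ccc([CH]C2OC(=O)C(C(=O)c3cc(Br)c(OC)c(Br)c3)=C2c2cc(Br)c(OC)c(Br)c2)cc1 | intermediate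
12 | C6 benzylic cation, ring-closed butenolide, racemic at transient C5 (not isolated) | COc1ccc([CH+]C2OC(=O)C(C(=O)c3cc(Br)c(OC)c(Br)c3)=C2c2cc(Br)c(OC)c(Br)c2)cc1 | intermediate
13 | tri-O-methylcadiolide A, Z | O=C1O/C(=C\c2ccc(OC)cc2)C(c2cc(Br)c(OC)c(Br)c2)=C1C(=O)c1cc(Br)c(OC)c(Br)c1 | intermediate
14 | tris(O-dibromoboryl) derivative of cadiolide A, Z (not isolated) | O=C1O/C(=C\c2ccc(OB(Br)Br)cc2)C(c2cc(Br)c(OB(Br)Br)c(Br)c2)=C1C(=O)c1cc(Br)c(OB(Br)Br)c(Br)c1 | intermediate
15 | cadiolide A, Z | O=C1O/C(=C\c2ccc(O)cc2)C(c2cc(Br)c(O)c(Br)c2)=C1C(=O)c1cc(Br)c(O)c(Br)c1 | target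

Total step count: 5.
Longest linear sequence: 5 steps (1 → 2 → 4 → 6 → 13 → 15). Compounds 5 and 7 enter as purchased.

Steps most likely to fail

1. Step 4 (Proposed new method).
- What may go wrong: The aroyl radical may add to the styryl double bond instead of the alkyne. Slow rotation of the ester from its s-trans to its s-cis form may let the vinyl radical abstract hydrogen before it can close the ring. Energy transfer from the catalyst may also scramble the alkene geometry or feed side reactions of the coloured product.
- Fallback: The fallback uses known chemistry only, sets out from 7 and 2, and returns at 13. Acid 7 is condensed with Meldrum's acid (DCC, DMAP, CH2Cl2) to the acyl Meldrum's acid F1. Alkyne 2 is oxidised with PhI(OCOCF3)2 in aqueous MeCN to the α-hydroxy ketone F2. Heating F1 with F2 in toluene releases the aroylketene F3, which the hydroxyl group of F2 traps as the β-keto ester F4. Et3N in the same pot closes F4 by intramolecular Knoevenagel condensation to the 3-aroyl-4-arylfuran-2(5H)-one F5. A piperidine-mediated vinylogous aldol condensation of F5 with 4-methoxybenzaldehyde in MeOH should then give 13 as the thermodynamic Z isomer.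

2. Step 3.
- What may go wrong: Regiocontrol may erode towards Markovnikov addition. The metal may induce loss of CO2 from the alkynoic acid. The conjugated alkyne may bind and deactivate the catalyst.
- Fallback: The fallback replaces the catalytic addition by enolate O-acylation, sets out from 4, and returns at 6. Acid 4 is converted with oxalyl chloride and catalytic DMF into the arylpropioloyl chloride F6. (4-Methoxyphenyl)acetaldehyde is deprotonated with KHMDS in THF at −78 °C to the potassium enolate F7. O-Acylation of F7 with F6 should give 6 together with its E isomer F8. Both isomers are usable because step 4 erases this geometry.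

3. Step 2.
- What may go wrong: The carboxylation is reversible, so protodecarboxylation of the silver or caesium propiolate during the reaction or the acidification may stall conversion.
- Fallback: The fallback is the classical cinnamic acid route. It sets out from 1, returns at 4, and bypasses steps 1 and 2. A Knoevenagel–Doebner condensation of 1 with malonic acid (pyridine, piperidine, 100 °C) passes through the arylidenemalonic acid F9 to the (E)-cinnamic acid F10. Anti addition of Br2 in CHCl3 gives the racemic erythro dibromo acid F11. Double dehydrobromination with KOH in refluxing EtOH followed by acidification gives 4.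

Further compounds
F1 | step 4 | 5-[(3,5-dibromo-4-methoxyphenyl)(hydroxy)methylidene]-2,2-dimethyl-1,3-dioxane-4,6-dione | COc1c(Br)cc(C(O)=C2C(=O)OC(C)(C)OC2=O)cc1Br
F2 | step 4 | 1-(3,5-dibromo-4-methoxyphenyl)-2-hydroxyethan-1-one | COc1c(Br)cc(C(=O)CO)cc1Br
F3 | step 4 | (3,5-dibromo-4-methoxybenzoyl)ketene | COc1c(Br)cc(C(=O)C=C=O)cc1Br
F4 | step 4 | 2-(3,5-dibromo-4-methoxyphenyl)-2-oxoethyl 3-(3,5-dibromo-4-methoxyphenyl)-3-oxopropanoate | COc1c(Br)cc(C(=O)CC(=O)OCC(=O)c2cc(Br)c(OC)c(Br)c2)cc1Br
F5 | step 4 | 3-(3,5-dibromo-4-methoxybenzoyl)-4-(3,5-dibromo-4-methoxyphenyl)furan-2(5H)-one | O=C1OCC(c2cc(Br)c(OC)c(Br)c2)=C1C(=O)c1cc(Br)c(OC)c(Br)c1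
F6 | step 3 | 3-(3,5-dibromo-4-methoxyphenyl)prop-2-ynoyl chloride | COc1c(Br)cc(C#CC(=O)Cl)cc1Br
F7 | step 3 | potassium 2-(4-methoxyphenyl)ethenolate (E/Z mixture) | COc1ccc(C=C[O-])cc1.[K+]
F8 | step 3 | (E)-2-(4-methoxyphenyl)ethenyl 3-(3,5-dibromo-4-methoxyphenyl)prop-2-ynoate | COc1ccc(/C=C/OC(=O)C#Cc2cc(Br)c(OC)c(Br)c2)cc1
F9 | step 2 | 2-(3,5-dibromo-4-methoxybenzylidene)malonic acid | COc1c(Br)cc(C=C(C(=O)O)C(=O)O)cc1Br
F10 | step 2 | (E)-3-(3,5-dibromo-4-methoxyphenyl)prop-2-enoic acid | COc1c(Br)cc(/C=C/C(=O)O)cc1Br
F11 | step 2 | rac-(2R,3S)-2,3-dibromo-3-(3,5-dibromo-4-methoxyphenyl)propanoic acid (one enantiomer drawn) | OC(=O)[C@@H](Br)[C@@H](Br)c1cc(Br)c(OC)c(Br)c1
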